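## Analysis of the target

Target 17 is a 1,2-dihydronaphthalene. Ring A is aromatic and carries a 6,7-catechol. Ring B holds a C3=C4 double bond conjugated to ring A, carboxyl groups at C2 and C3, and a 6-carboxy-2-oxo-2H-pyran-4-yl group at C1. The only stereocentres are the neighbouring carbons C1 (R) and C2 (S). The pyranone at C1 and the carboxyl group at C2 lie on opposite faces of ring B (1,2-trans), the arrangement in which both can sit pseudoaxial and which should be the more stable one.

Both centres carry an acidic hydrogen. C1–H is benzylic to ring A and vinylogous to the lactone carbonyl group; C2–H is α to a carboxyl group and allylic. Either can epimerise, and loss of both hydrogens makes ring B aromatic and erases both centres. The pyranone is an electron-poor enol lactone that is opened by nucleophiles and bases, accepts electrons and absorbs light, and the catechol is easily oxidised.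

The difficulty is to place this heterocycle on a benzylic stereocentre with absolute control, next to a second labile centre, without aromatising ring B and without having to build the pyranone late on a fragile scaffold.

The strategy rests on one reading of ring B. C3 and C4 are the two carbons of a propiolic ester. C2 bears a carboxyl group and can be the ketone carbon of an α-keto ester. C1 and C2, together with the ring A carbons C8a and C4a, are the four carbons of a benzocyclobutenol, whose strained aryl–carbinol bond (C2–C4a) can be traded for the bonds C4–C4a and C2–C3. In the ring-opened stage C1–H lies between ring A, the pyranone and the ketone, so C1 is configurationally mobile exactly when a chiral catalyst closes the ring.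

## Retrosynthetic reasoning

**17 to 15 (no skeletal bond cut).** The three acids and the catechol are unmasked last, from triester 16 and before that from the fully methylated trans triester 15. Methyl groups are the smallest protection that survives Lewis acid, light, rhodium and a one-electron reductant. Their removal needs only a boron Lewis acid and aqueous acid, neither of which deprotonates C1–H or C2–H.

**15 to 14 (C2 configuration).** The C2–H bond has to be made on a planar C2, and any external proton donor approaches the face away from the pseudoaxial pyranone. That places the ester cis to the pyranone, as in cis triester 14, not trans as in the target. The trans arrangement of 15 is therefore reached by a separate equilibration at C2, driven by the stability of the diaxial isomer. This is why the route does not count on the reduction step to deliver the trans compound directly.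

**14 to 13 (C2–H from C2–OH).** The C2 hydrogen is traced back to a tertiary hydroxyl group in carbinol 13. The C2–O bond is α to an ester and allylic to the C3=C4 acrylate, so it is the bond in 13 most easily broken by electron transfer. Accepting an extra oxygen at C2 is what allows C2 to be a ketone carbon in the ring closure.

**13 to 11 and 12 (C4–C4a and C2–C3).** Ring B is cut at these two bonds, which gives methyl propiolate 12 and benzocyclobutenol 11. Cutting here keeps the pyranone and all three ester carbons in place on the fragments, and uses ring strain to make an aryl–metal bond next to a ketone without any halide or organometallic reagent that the pyranone would not survive. The forward reaction has to open the four-membered ring at the aryl–carbinol bond, insert the alkyne with the aryl group going to the unsubstituted carbon, close ring B onto the ketone, and choose one C1 configuration while C1 is mobile.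

**11 to 9 (C7–C8 of the four-membered ring, which becomes C1–C2).** The benzocyclobutenol comes from aryl glyoxylate 9 by bonding the benzylic carbon to the ketone carbon. The ketone of 9 sits five atoms from the doubly activated benzylic hydrogens, the geometry required for a photochemical hydrogen transfer and ring closure. No base is involved, which matters because 11 would reopen under base.

**9 to 7 and 8 (aryl–acyl bond).** The α-keto ester is attached to ring A of benzylpyranone 7 with methyl chlorooxoacetate 8. The position ortho to the benzyl carbon and para to a methoxy group is the most activated one, so the electrophilic substitution puts the acyl group where the four-membered ring needs it.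

**7 to 5 and 6 (benzylic carbon–ring A bond).** This bond is made by cross-coupling bromomethylpyranone 5 with (3,4-dimethoxyphenyl)boronic acid 6. The electrophile is on the pyranone side because its methyl group can be brominated directly, and the boronic acid is commercial.

**5 to 4 to 1 and 2 (pyranone ring).** Bromide 5 comes from 4-methylpyranone 4. The ring of 4 is cut at the lactone C–O bond and at the bond between the γ-carbon of methyl 3-methylbut-2-enoate 1 and an oxalyl carbon of dimethyl oxalate 2. Building the heterocycle first, from two bulk esters, means it never has to be assembled on the dihydronaphthalene.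

## Alternatives that were turned down

**Alternative 1:** Ring B is cut at C1–C2. In the forward direction the silyl ketene acetal of a benzo-fused six-membered lactone, whose ring oxygen sits on the future C4 and which carries the diester alkene there, undergoes an Ireland–Claisen rearrangement. The C1–C2 bond forms, the O–C4 bond breaks, the C3=C4 bond appears, and the lactone contracts to the carbocycle A1, (1R,2S)-6,7-dimethoxy-2,3-bis(methoxycarbonyl)-1,2-dihydronaphthalene-1-carboxylic acid (cis).
- For it: the rearrangement is a well-understood pericyclic reaction, its cyclic transition state fixes the relative configuration, and a stereocentre at the lactone carbinol carbon would be transferred to C1 and C2. On predictability of the key step it is stronger than the chosen route.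
- Against it: A1 carries a carboxyl group at C1, not the pyranone, and is 1,2-cis. The six-carbon heterocycle would have to be built on a centre that is benzylic, α to a carbonyl group and next to a second epimerisable centre, and one centre would still need inversion.
- Comparison: the chosen route carries the finished pyranone from the second compound onward and makes both ring bonds in one catalytic step. It pays for this with an unproven stereochemical event.

**Alternative 2:** Ring B is cut at C1–C8a, C4–C4a and C3=C4. A symmetrical dimethoxy-aryne takes up the enolate carbon of an acyclic formyl ester, the formyl group migrates to the neighbouring ring carbon, and a phosphonate carbanion in the same chain olefinates the new aldehyde. The product is A2, 1-tert-butyl 2,3-dimethyl (1S,2S)-6,7-dimethoxy-1,2-dihydronaphthalene-1,2,3-tricarboxylate (trans).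
- For it: three bonds form in one flask, the aryne is symmetrical so there is no regiochemical question, and the trans arrangement is reached directly. In convergence it matches the chosen route.
- Against it: the acyclic precursor has three adjacent acidic CH groups and a formyl group prone to self-condensation, the absolute configuration has no obvious source, and C1 of A2 again bears only an ester from which the pyranone would have to be grown.
- Comparison: the chosen route answers both the absolute configuration (through the ligand) and the heterocycle (through the starting material) in its design.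

**Alternative 3:** Ring B is cut at C2–C3. Zerovalent palladium inserts into a C3–Br bond of a bromoacrylate, the ester enolate at C2 displaces bromide on palladium, and reductive elimination closes the ring. The product is A3, dimethyl (1R,2S)-1-[3,4-bis(benzyloxy)phenyl]-6,7-dimethoxy-1,2-dihydronaphthalene-2,3-dicarboxylate.
- For it: C1 would come from an established asymmetric conjugate arylation, and the ring closure puts the new bond at C2 anti to the C1 aryl group, so the trans isomer forms without an epimerisation. On both stereochemical points it is stronger than the chosen route.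
- Against it: the group at C1 of A3 is a protected catechol. Turning it into the 6-carboxy-2-pyranone needs a regioselective oxidative cleavage next to one phenol oxygen and relactonisation, for which there is no dependable chemical method, least of all beside the second oxygenated ring A. Hydrogenolysis of the benzyl ethers would also threaten the C3=C4 bond.
- Comparison: A3 stops one ring short of the target, whereas the chosen route ends in three routine steps after ring B is closed.

Key step: step 6

## Assumptions

- The enantiomer of BINAP that favours the (1R) configuration is used in step 6.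
- The 1,2-trans triester 15 is taken to be more stable than its cis epimer 14, because only the trans isomer can hold the pyranone and the C2 ester both pseudoaxial.

## Route

Step 1
Reactants: 1 methyl 3-methylbut-2-enoate; 2 dimethyl oxalate
Product: 4 methyl 4-methyl-2-oxo-2H-pyran-6-carboxylate, via dimethyl 2-hydroxy-4-methylhexa-2,4-dienedioate 3 (not isolated)
Conditions: NaOMe, MeOH–Et2O, 0 °C to rt; then HCl, MeOH, reflux
Reagents that add atoms: none
Why: Vinylogous Claisen condensation: the dienolate of 1 is acylated by 2 at the γ-carbon and the product is held as the stabilised enolate of 3. Acid then lactonises the enol oxygen onto the ester group, and the conjugated 2-pyranone is the driving force.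

Step 2
Reactants: 4 methyl 4-methyl-2-oxo-2H-pyran-6-carboxylate
Product: 5 methyl 4-(bromomethyl)-2-oxo-2H-pyran-6-carboxylate
Conditions: NBS, AIBN (cat.), PhCF3, 85 °C
Reagents that add atoms: N-bromosuccinimide, O=C1CCC(=O)N1Br
Why: Wohl–Ziegler bromination: the C4 methyl group is allylic to the C3=C4 bond of the pyranone and gives a delocalised radical. The electron-poor ring resists electrophilic bromination, and one equivalent of reagent limits dibromination.

Step 3
Reactants: 5 methyl 4-(bromomethyl)-2-oxo-2H-pyran-6-carboxylate; 6 (3,4-dimethoxyphenyl)boronic acid
Product: 7 methyl 4-[(3,4-dimethoxyphenyl)methyl]-2-oxo-2H-pyran-6-carboxylate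
Conditions: Pd(PPh3)4 (5 mol%), K3PO4, toluene, 80 °C
Reagents that add atoms: none
Why: Suzuki–Miyaura coupling of an allylic-type sp3 bromide: oxidative addition of the activated C–Br bond to zerovalent palladium is fast and the resulting alkylpalladium has no β-hydrogen. Solid phosphate in toluene spares the lactone and the ester.

Step 4
Reactants: 7 methyl 4-[(3,4-dimethoxyphenyl)methyl]-2-oxo-2H-pyran-6-carboxylate; 8 methyl chlorooxoacetate
Product: 9 methyl 4-{[4,5-dimethoxy-2-(2-methoxy-2-oxoacetyl)phenyl]methyl}-2-oxo-2H-pyran-6-carboxylate
Conditions: AlCl3 (3 equiv), CH2Cl2, 0 °C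
Reagents that add atoms: none
Why: Friedel–Crafts acylation: the acyl chloride–AlCl3 complex attacks the veratrole ring para to one methoxy group and ortho to the benzyl carbon, the most activated position that is still accessible. The pyranone is too electron-poor to compete and the keto ester product is deactivated toward a second acylation.

Step 5
Reactants: 9 methyl 4-{[4,5-dimethoxy-2-(2-methoxy-2-oxoacetyl)phenyl]methyl}-2-oxo-2H-pyran-6-carboxylate
Product: 11 methyl 7-hydroxy-3,4-dimethoxy-8-[6-(methoxycarbonyl)-2-oxo-2H-pyran-4-yl]bicyclo[4.2.0]octa-1,3,5-triene-7-carboxylate (racemic; both diastereomers), via photoenol 10 (not isolated)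
Conditions: hν (390–405 nm LED), degassed MeCN, 20 °C, flow
Reagents that add atoms: none
Why: Norrish–Yang photocyclisation: the excited aryl ketone abstracts a benzylic hydrogen through a six-membered transition state, and the resulting hydroxy-o-quinodimethane 10 closes thermally by conrotatory 4π electrocyclisation to the benzocyclobutenol. Long-wavelength light addresses the keto ester and leaves the pyranone chromophore unexcited. The configuration of the two new centres is irrelevant because step 6 erases one and equilibrates the other.

Step 6
Reactants: 11 methyl 7-hydroxy-3,4-dimethoxy-8-[6-(methoxycarbonyl)-2-oxo-2H-pyran-4-yl]bicyclo[4.2.0]octa-1,3,5-triene-7-carboxylate; 12 methyl propiolate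
Product: 13 dimethyl (1R,2R)-2-hydroxy-6,7-dimethoxy-1-[6-(methoxycarbonyl)-2-oxo-2H-pyran-4-yl]-1,2-dihydronaphthalene-2,3-dicarboxylate
Conditions: [Rh(OH)(cod)]2 (2.5 mol%), BINAP (6 mol%, antipode giving the (1R) product), 12 (2.5 equiv) added over 6 h, toluene, 40 °C
Reagents that add atoms: none
Why: Proposed new method: exchange of the hydroxyl group of 11 onto the hydroxorhodium–BINAP complex gives a monovalent rhodium alkoxide, which undergoes β-carbon elimination of the aryl–carbinol bond, driven by the strain of the four-membered ring, to an arylrhodium at C4a with the α-keto ester now on the benzylic carbon C1. Syn-carbometalation of 12 puts the aryl group on the unsubstituted carbon (C4–C4a bond) and rhodium next to the ester, and this alkenylrhodium adds to the ketone (C2–C3 bond) to give the rhodium alkoxide of 13, which is released by exchange with the next molecule of 11. The closest known reaction type is the rhodium-catalysed ring opening of benzocyclobutenols at the aryl–carbinol bond with alkyne insertion and carbonyl addition to 1,2-dihydronaphthalen-2-ols; new here are the acidic stereogenic C1–H and its dynamic kinetic resolution. Ring B closes by 6-exo-trig addition of the alkenyl–rhodium bond across the C2 carbonyl group. C1 is controlled by the bisphosphine: in the ring-opened intermediates C1–H lies between ring A, the pyranone and the keto ester, enolisation interconverts the two C1 epimers faster than the ring closes, and the chiral catalyst lets one of them cyclise faster. C2 is set relative to C1 in the four-centre addition, in which the carbonyl oxygen points to rhodium in the ring plane and the ester goes pseudoaxial, anti to the pseudoaxial pyranone; this centre is removed in step 7. The step needs cleavage of the aryl–carbinol bond in preference to the C7–C8 bond (a neutral rhodium alkoxide near room temperature, no added base), aryl addition to the β-carbon (polarisation of the propiolate and the stabilised α-rhodio ester), and alkyne insertion ahead of protonation of the arylrhodium (12 fed continuously, which also keeps acetylide formation low).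

Step 7
Reactants: 13 dimethyl (1R,2R)-2-hydroxy-6,7-dimethoxy-1-[6-(methoxycarbonyl)-2-oxo-2H-pyran-4-yl]-1,2-dihydronaphthalene-2,3-dicarboxylate
Product: 14 dimethyl (1R,2R)-6,7-dimethoxy-1-[6-(methoxycarbonyl)-2-oxo-2H-pyran-4-yl]-1,2-dihydronaphthalene-2,3-dicarboxylate (1,2-cis)
Conditions: SmI2 (2.5 equiv), THF–MeOH, −78 to −40 °C
Reagents that add atoms: none
Why: Reductive cleavage of an α-hydroxy ester by SmI2: the hydroxy ester chelates divalent samarium, electron transfer expels the C2 oxygen (helped by the allylic position of C2), and a second electron gives a samarium dienolate that methanol protonates at C2, so the C3=C4 bond stays in place. The proton arrives on the face away from the pseudoaxial pyranone, which leaves the ester cis to it (C2 R). C1 is untouched because the dienolate is quenched as it forms.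

Step 8
Reactants: 14 dimethyl (1R,2R)-6,7-dimethoxy-1-[6-(methoxycarbonyl)-2-oxo-2H-pyran-4-yl]-1,2-dihydronaphthalene-2,3-dicarboxylate (1,2-cis)
Product: 15 dimethyl (1R,2S)-6,7-dimethoxy-1-[6-(methoxycarbonyl)-2-oxo-2H-pyran-4-yl]-1,2-dihydronaphthalene-2,3-dicarboxylate (1,2-trans)
Conditions: DBU (0.2 equiv), toluene, 0 °C to rt, argon
Reagents that add atoms: none
Why: Base-mediated epimerisation α to an ester: DBU reversibly removes the pseudoaxial C2–H, which is aligned with its ester carbonyl group and the C3=C4 bond, and α-reprotonation of the dienolate returns the 1,2-dihydronaphthalene; the equilibrium should favour the trans isomer, in which pyranone and ester are both pseudoaxial and free of strain against H-8 and the C3 ester. C1–H lies near the plane of ring A and its removal would cost the cyclic conjugation of the pyranone, so C2 is expected to exchange first. Catalytic base, low temperature and short contact are chosen to keep it so.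

Step 9
Reactants: 15 dimethyl (1R,2S)-6,7-dimethoxy-1-[6-(methoxycarbonyl)-2-oxo-2H-pyran-4-yl]-1,2-dihydronaphthalene-2,3-dicarboxylate
Product: 16 dimethyl (1R,2S)-6,7-dihydroxy-1-[6-(methoxycarbonyl)-2-oxo-2H-pyran-4-yl]-1,2-dihydronaphthalene-2,3-dicarboxylate
Conditions: BBr3 (8 equiv), CH2Cl2, −78 to 0 °C; then H2O
Reagents that add atoms: none
Why: Lewis acid dealkylation of aryl methyl ethers with BBr3: boron binds the ether oxygen and bromide attacks the methyl group. At or below 0 °C the methyl esters should largely remain, and any ester that is cleaved converges in step 10. Neither base nor hot protic acid reaches C1–H or C2–H.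

Step 10
Reactants: 16 dimethyl (1R,2S)-6,7-dihydroxy-1-[6-(methoxycarbonyl)-2-oxo-2H-pyran-4-yl]-1,2-dihydronaphthalene-2,3-dicarboxylate
Product: 17 (1R,2S)-1-(6-carboxy-2-oxo-2H-pyran-4-yl)-6,7-dihydroxy-1,2-dihydronaphthalene-2,3-dicarboxylic acid
Conditions: 3 M HCl, 1,4-dioxane, 70 °C, argon
Reagents that add atoms: water, O
Why: Acid-catalysed ester hydrolysis of the three methyl esters by acyl–oxygen cleavage. The 2-pyranone ring, which is itself formed under acid in step 1, and the catechol (under argon) should tolerate the medium, and no base is present at the two acidic C–H centres.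

## Compound list

1 | methyl 3-methylbut-2-enoate | CC(C)=CC(=O)OC | starting material
2 | dimethyl oxalate | COC(=O)C(=O)OC | starting material
3 | dimethyl 2-hydroxy-4-methylhexa-2,4-dienedioate (present as its sodium enolate; double-bond geometry not fixed) | COC(=O)C(O)=CC(C)=CC(=O)OC | intermediate
4 | methyl 4-methyl-2-oxo-2H-pyran-6-carboxylate | COC(=O)c1cc(C)cc(=O)o1 | intermediate
5 | methyl 4-(bromomethyl)-2-oxo-2H-pyran-6-carboxylate | COC(=O)c1cc(CBr)cc(=O)o1 | intermediate
6 | (3,4-dimethoxyphenyl)boronic acid | COc1ccc(B(O)O)cc1OC | starting material
7 | methyl 4-[(3,4-dimethoxyphenyl)methyl]-2-oxo-2H-pyran-6-carboxylate | COC(=O)c1cc(Cc2ccc(OC)c(OC)c2)cc(=O)o1 | intermediate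
8 | methyl chlorooxoacetate | COC(=O)C(=O)Cl | starting material
9 | methyl 4-{[4,5-dimethoxy-2-(2-methoxy-2-oxoacetyl)phenyl]methyl}-2-oxo-2H-pyran-6-carboxylate | COC(=O)C(=O)c1cc(OC)c(OC)cc1Cc1cc(C(=O)OC)oc(=O)c1 | intermediate
10 | methyl 2-hydroxy-2-{3,4-dimethoxy-6-[(6-methoxycarbonyl-2-oxo-2H-pyran-4-yl)methylidene]cyclohexa-2,4-dien-1-ylidene}acetate (photoenol; geometry not fixed) | COC(=O)C(O)=C1C=C(OC)C(OC)=CC1=Cc1cc(C(=O)OC)oc(=O)c1 | intermediate
11 | methyl 7-hydroxy-3,4-dimethoxy-8-[6-(methoxycarbonyl)-2-oxo-2H-pyran-4-yl]bicyclo[4.2.0]octa-1,3,5-triene-7-carboxylate (racemic; both relative configurations at C7 and C8) | COC(=O)C1(O)C(c2cc(C(=O)OC)oc(=O)c2)c2cc(OC)c(OC)cc21 | intermediate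
12 | methyl propiolate | C#CC(=O)OC | starting material
13 | dimethyl (1R,2R)-2-hydroxy-6,7-dimethoxy-1-[6-(methoxycarbonyl)-2-oxo-2H-pyran-4-yl]-1,2-dihydronaphthalene-2,3-dicarboxylate (hydroxyl cis to the pyranone) | COC(=O)C1=Cc2cc(OC)c(OC)cc2[C@@H](c2cc(C(=O)OC)oc(=O)c2)[C@]1(O)C(=O)OC | intermediate
14 | dimethyl (1R,2R)-6,7-dimethoxy-1-[6-(methoxycarbonyl)-2-oxo-2H-pyran-4-yl]-1,2-dihydronaphthalene-2,3-dicarboxylate (1,2-cis) | COC(=O)C1=Cc2cc(OC)c(OC)cc2[C@@H](c2cc(C(=O)OC)oc(=O)c2)[C@H]1C(=O)OC | intermediate
15 | dimethyl (1R,2S)-6,7-dimethoxy-1-[6-(methoxycarbonyl)-2-oxo-2H-pyran-4-yl]-1,2-dihydronaphthalene-2,3-dicarboxylate (1,2-trans) | COC(=O)C1=Cc2cc(OC)c(OC)cc2[C@@H](c2cc(C(=O)OC)oc(=O)c2)[C@@H]1C(=O)OC | intermediate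
16 | dimethyl (1R,2S)-6,7-dihydroxy-1-[6-(methoxycarbonyl)-2-oxo-2H-pyran-4-yl]-1,2-dihydronaphthalene-2,3-dicarboxylate | COC(=O)C1=Cc2cc(O)c(O)cc2[C@@H](c2cc(C(=O)OC)oc(=O)c2)[C@@H]1C(=O)OC | intermediate
17 | (1R,2S)-1-(6-carboxy-2-oxo-2H-pyran-4-yl)-6,7-dihydroxy-1,2-dihydronaphthalene-2,3-dicarboxylic acid | O=C(O)C1=Cc2cc(O)c(O)cc2[C@@H](c2cc(C(=O)O)oc(=O)c2)[C@@H]1C(=O)O | target

## Step count and least certain steps

Total step count: 10. Longest linear sequence: 10 steps (1 to 17); compounds 2, 6, 8 and 12 enter as purchased reagents.

**Step 6 (key step).** Three processes can take the material off course.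
- The acidic C1–H of the ring-opened intermediate can protonate the aryl–rhodium bond before the alkyne inserts, which gives the ring-opened ketone and no ring B.
- The four-membered ring can open at the C7–C8 bond, which returns 9.
- Equilibration at C1 can be slower than ring closure onto the very electrophilic keto ester, which leaves the product with low enantiomeric purity.

Fallback, from 11 back to 13: the annulation is run in its established form with [Rh(OH)(cod)]2 alone and no chiral ligand, which should give racemic dimethyl 2-hydroxy-6,7-dimethoxy-1-[6-(methoxycarbonyl)-2-oxo-2H-pyran-4-yl]-1,2-dihydronaphthalene-2,3-dicarboxylate F1. The enantiomers of F1 are separated by preparative chromatography on a chiral stationary phase, and the (1R) enantiomer is 13.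

**Step 5.** The photoenol may return to the ketone faster than it closes, energy transfer to the pyranone may trigger its own photochemistry, and the strained donor–acceptor benzocyclobutenol may reopen to 9 on silica or with traces of base.

Fallback, from 7 back to 13, generating the same arylrhodium from boron and not from a four-membered ring:
- Electrophilic bromination of ring A of 7 (N-bromosuccinimide, MeCN, dark) gives methyl 4-[(2-bromo-4,5-dimethoxyphenyl)methyl]-2-oxo-2H-pyran-6-carboxylate F2.
- Miyaura borylation (bis(pinacolato)diboron, PdCl2(dppf), KOAc, dioxane) gives methyl 4-{[4,5-dimethoxy-2-(4,4,5,5-tetramethyl-1,3,2-dioxaborolan-2-yl)phenyl]methyl}-2-oxo-2H-pyran-6-carboxylate F3.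
- Claisen acylation of the doubly activated CH2 group with 2 (LiN(SiMe3)2, THF, −78 °C) gives methyl 4-{1-[4,5-dimethoxy-2-(4,4,5,5-tetramethyl-1,3,2-dioxaborolan-2-yl)phenyl]-3-methoxy-2,3-dioxopropyl}-2-oxo-2H-pyran-6-carboxylate F4.
- With [Rh(OH)(cod)]2, BINAP (enantiomer chosen for the (1R) configuration) and 12 in aqueous dioxane, boron-to-rhodium transmetalation, alkyne insertion and carbonyl addition lead to 13.

**Step 7.** Electron transfer to the pyranone ester or to the arylacrylate may compete with cleavage of the C2–O bond and lead to over-reduction, and part of the dienolate may be protonated at C4, which moves the double bond to C2=C3.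

Fallback, from 13 back to 14: acylation with methyl chloroformate (pyridine, DMAP cat., CH2Cl2, 0 °C) gives dimethyl (1R,2R)-6,7-dimethoxy-2-[(methoxycarbonyl)oxy]-1-[6-(methoxycarbonyl)-2-oxo-2H-pyran-4-yl]-1,2-dihydronaphthalene-2,3-dicarboxylate F5. Allylic reduction (Pd(OAc)2, PBu3, HCO2NH4, THF) ionises the allylic carbonate on the face away from the pyranone and delivers hydride from palladium to C2 on that face. No electron-transfer reagent is involved, and the product is 14.

**Step 8.** The base may also remove C1–H, which erodes or inverts the absolute configuration. Prolonged contact may move the double bond to C2=C3 or C1=C2, or allow air oxidation to the aromatic ring.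

Fallback, from 11 back to 15, used if C1 proves the more mobile centre (the two centres then exchange roles):
- Step 6 is run with the other enantiomer of BINAP to give dimethyl (1S,2S)-2-hydroxy-6,7-dimethoxy-1-[6-(methoxycarbonyl)-2-oxo-2H-pyran-4-yl]-1,2-dihydronaphthalene-2,3-dicarboxylate F6.
- SmI2 as in step 7 sets C2 cis to this C1 and gives dimethyl (1S,2S)-6,7-dimethoxy-1-[6-(methoxycarbonyl)-2-oxo-2H-pyran-4-yl]-1,2-dihydronaphthalene-2,3-dicarboxylate F7, whose C2 already has the configuration of the target.
- The base step then inverts C1 to the stable trans isomer, which is 15.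

This fallback presupposes a clear difference in mobility between the two centres; if they exchange at similar rates it does not rescue the enantiopurity.

**Step 10.** Hydrolysis of the hindered C2 ester may be slow, and long heating in acid may allow epimerisation through the protonated pyranone or oxidation of the catechol.

Fallback, from 15 directly to 17: excess BBr3 in CH2Cl2 at room temperature cleaves the two aryl methyl ethers and, by bromide attack on the ester methyl groups, the three methyl esters in one operation, and aqueous work-up gives 17 without a hydrolysis step.

## Further compounds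

F1 | step 6 | racemic dimethyl 2-hydroxy-6,7-dimethoxy-1-[6-(methoxycarbonyl)-2-oxo-2H-pyran-4-yl]-1,2-dihydronaphthalene-2,3-dicarboxylate (both enantiomers) | COC(=O)C1=Cc2cc(OC)c(OC)cc2C(c2cc(C(=O)OC)oc(=O)c2)C1(O)C(=O)OC
F2 | step 5 | methyl 4-[(2-bromo-4,5-dimethoxyphenyl)methyl]-2-oxo-2H-pyran-6-carboxylate | COC(=O)c1cc(Cc2cc(OC)c(OC)cc2Br)cc(=O)o1
F3 | step 5 | methyl 4-{[4,5-dimethoxy-2-(4,4,5,5-tetramethyl-1,3,2-dioxaborolan-2-yl)phenyl]methyl}-2-oxo-2H-pyran-6-carboxylate | COC(=O)c1cc(Cc2cc(OC)c(OC)cc2B2OC(C)(C)C(C)(C)O2)cc(=O)o1
F4 | step 5 | methyl 4-{1-[4,5-dimethoxy-2-(4,4,5,5-tetramethyl-1,3,2-dioxaborolan-2-yl)phenyl]-3-methoxy-2,3-dioxopropyl}-2-oxo-2H-pyran-6-carboxylate (racemic; largely enolised) | COC(=O)C(=O)C(c1cc(C(=O)OC)oc(=O)c1)c1cc(OC)c(OC)cc1B1OC(C)(C)C(C)(C)O1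
F5 | step 7 | dimethyl (1R,2R)-6,7-dimethoxy-2-[(methoxycarbonyl)oxy]-1-[6-(methoxycarbonyl)-2-oxo-2H-pyran-4-yl]-1,2-dihydronaphthalene-2,3-dicarboxylate | COC(=O)C1=Cc2cc(OC)c(OC)cc2[C@@H](c2cc(C(=O)OC)oc(=O)c2)[C@]1(OC(=O)OC)C(=O)OC
F6 | step 8 | dimethyl (1S,2S)-2-hydroxy-6,7-dimethoxy-1-[6-(methoxycarbonyl)-2-oxo-2H-pyran-4-yl]-1,2-dihydronaphthalene-2,3-dicarboxylate | COC(=O)C1=Cc2cc(OC)c(OC)cc2[C@H](c2cc(C(=O)OC)oc(=O)c2)[C@@]1(O)C(=O)OC
F7 | step 8 | dimethyl (1S,2S)-6,7-dimethoxy-1-[6-(methoxycarbonyl)-2-oxo-2H-pyran-4-yl]-1,2-dihydronaphthalene-2,3-dicarboxylate (1,2-cis) | COC(=O)C1=Cc2cc(OC)c(OC)cc2[C@H](c2cc(C(=O)OC)oc(=O)c2)[C@@H]1C(=O)OC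
F0 | step 10 | none | none
A1 | alternative 1 | (1R,2S)-6,7-dimethoxy-2,3-bis(methoxycarbonyl)-1,2-dihydronaphthalene-1-carboxylic acid (cis) | COC(=O)C1=Cc2cc(OC)c(OC)cc2[C@H](C(=O)O)[C@@H]1C(=O)OC
A2 | alternative 2 | 1-tert-butyl 2,3-dimethyl (1S,2S)-6,7-dimethoxy-1,2-dihydronaphthalene-1,2,3-tricarboxylate (trans) | COC(=O)C1=Cc2cc(OC)c(OC)cc2[C@@H](C(=O)OC(C)(C)C)[C@@H]1C(=O)OC
A3 | alternative 3 | dimethyl (1R,2S)-1-[3,4-bis(benzyloxy)phenyl]-6,7-dimethoxy-1,2-dihydronaphthalene-2,3-dicarboxylate | COC(=O)C1=Cc2cc(OC)c(OC)cc2[C@@H](c2ccc(OCc3ccccc3)c(OCc3ccccc3)c2)[C@@H]1C(=O)OC
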